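## Retrosynthetic overview

- Niruriflavone ⇒ (cleave the neopentyl sulfonate, hydrogenolyse the O5 and O7 benzyl ethers) the neopentyl ester of 5,7-bis(benzyloxy)-4'-methoxyflavone-6-sulfonic acid.
- Ring C is cut in one operation at C8a–O1, C4a–C4 and O1–C2. This gives a 4a,8a-aryne of the fully substituted ring A and 3-(4-methoxyphenyl)propiolic acid, which supplies O1, C2, C3, C4 and ring B.
- Structural basis: C4a and C8a are adjacent carbons of ring A that hold the C4 carbonyl carbon and O1, and the C5 oxygen flanks C4a, so it can bias the aryne toward oxygen attack at C8a.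
- Aryne precursor (ortho-silyl aryl triflate) ⇐ ortho-bromophenol ⇐ phenol ⇐ 4-bromo-2,6-bis(benzyloxy) sulfonate ester ⇐ 4-bromo-2,6-difluorobenzenesulfonyl chloride, neopentyl alcohol, benzyl alcohol.
- Ring order: rings A and B are bought; ring C is the only ring formed (step 6). The target has no stereocenter.

Key step: step 6

Assumption: the target is taken as the free sulfonic acid, as drawn, so the last step ends with acidification of the sulfonate salt.

## Route

Step 1
Reactants: 1 4-bromo-2,6-difluorobenzenesulfonyl chloride; 2 neopentyl alcohol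
Product: 3 neopentyl 4-bromo-2,6-difluorobenzenesulfonate
Conditions: pyridine, CH2Cl2, 0 °C to rt
Reagents that add atoms: none
Why: Sulfonylation of a primary alcohol by the sulfonyl chloride with pyridine as base should give the ester; the neopentyl group is chosen because its quaternary β-carbon blocks SN2 attack on the ester carbon in all later steps.

Step 2
Reactants: 3 neopentyl 4-bromo-2,6-difluorobenzenesulfonate; 4 benzyl alcohol (2.1 equiv)
Product: 5 neopentyl 2,6-bis(benzyloxy)-4-bromobenzenesulfonate
Conditions: NaH, THF, 0 °C to 50 °C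
Reagents that add atoms: none
Why: Twofold nucleophilic aromatic substitution (addition–elimination): both fluorides sit ortho to the sulfonyl acceptor and fluoride leaves far faster than the para bromide, while the neopentyl ester offers benzyl oxide neither an accessible carbon nor a good leaving group at sulfur.

Step 3
Reactants: 5 neopentyl 2,6-bis(benzyloxy)-4-bromobenzenesulfonate
Product: 7 neopentyl 2,6-bis(benzyloxy)-4-hydroxybenzenesulfonate, via pinacol boronate 6 (not isolated)
Conditions: B2pin2, PdCl2(dppf), KOAc, dioxane, 90 °C; then H2O2 (30% aq), NaOH, THF, 0 °C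
Reagents that add atoms: bis(pinacolato)diboron, CC1(C)OB(OC1(C)C)B1OC(C)(C)C(C)(C)O1 (boron group of 6); hydrogen peroxide, OO (phenol oxygen of 7)
Why: Miyaura borylation of the aryl bromide followed by oxidation of the C–B bond (aryl shift from boron to peroxide oxygen) should turn the bromide into the phenol under conditions that leave the benzyl ethers and the neopentyl ester alone.

Step 4
Reactants: 7 neopentyl 2,6-bis(benzyloxy)-4-hydroxybenzenesulfonate
Product: 8 neopentyl 2,6-bis(benzyloxy)-3-bromo-4-hydroxybenzenesulfonate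
Conditions: NBS (1.0 equiv), CH2Cl2, −40 °C to 0 °C
Reagents that add atoms: N-bromosuccinimide, O=C1CCC(=O)N1Br
Why: Electrophilic aromatic bromination: the two free ring positions are equivalent and each is ortho to the phenol and ortho/para to the benzyloxy groups, so one equivalent of NBS at low temperature should give the monobromide.

Step 5
Reactants: 8 neopentyl 2,6-bis(benzyloxy)-3-bromo-4-hydroxybenzenesulfonate
Product: 12 neopentyl 2,6-bis(benzyloxy)-4-(trifluoromethylsulfonyloxy)-3-(trimethylsilyl)benzenesulfonate, via trimethylsilyl ether 9 (not isolated), via aryllithium 10 (not isolated), via lithium silylphenoxide 11 (not isolated)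
Conditions: HMDS, THF, 70 °C, then evaporation; n-BuLi, THF, −100 °C to −80 °C; Tf2O, −100 °C to −80 °C
Reagents that add atoms: hexamethyldisilazane, C[Si](C)(C)N[Si](C)(C)C; trifluoromethanesulfonic anhydride, O=S(=O)(OS(=O)(=O)C(F)(F)F)C(F)(F)F
Why: This is the standard ortho-silylaryl triflate sequence of O-silylation, bromine–lithium exchange, 1,3 oxygen-to-carbon silyl shift (retro-Brook rearrangement) and O-triflation of the lithium phenoxide; exchange at −100 °C is expected to outrun attack of butyllithium on the hindered sulfonate or on the benzylic hydrogens.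

Step 6
Reactants: 12 neopentyl 2,6-bis(benzyloxy)-4-(trifluoromethylsulfonyloxy)-3-(trimethylsilyl)benzenesulfonate; 13 3-(4-methoxyphenyl)propiolic acid (1.5 equiv)
Product: 16 neopentyl 5,7-bis(benzyloxy)-2-(4-methoxyphenyl)-4-oxo-4H-chromene-6-sulfonate, via aryne 14 (not isolated), via hydroxyaryl ynone 15 (not isolated)
Conditions: CsF (4 equiv), THF, 110 °C, sealed tube; then Et2NH, EtOH, rt
Reagents that add atoms: none
Why: Proposed new method: CsF strips the trimethylsilyl group and the neighbouring triflate leaves, so aryne 14 (triple bond C4a–C8a) forms slowly; the cesium carboxylate of 13 adds through oxygen at C8a, the resulting C4a carbanion attacks the carbonyl of its own aryl ester through a four-membered alkoxide, and ring opening delivers the phenoxide of ynone 15 with O1 on C8a and C4 on C4a. The closest known reaction type is the fluoride-triggered insertion of arynes into the C–O bond of simple carboxylic acids to give ortho-hydroxyaryl ketones, joined here to the familiar cyclisation of ortho-hydroxyaryl ynones, a combination not yet shown for arylpropiolic acids. Ring C, the only ring formed, closes by 6-endo-dig oxa-Michael addition of the C8a phenoxide to the ynone β-carbon (O1–C2), and the proton originally on the acid, held as bifluoride, ends on C3. No stereocenter is created. The step needs regiocontrol in the carboxylate addition, which the C5 benzyloxy group beside C4a should secure by making C8a the more electrophilic and less hindered aryne carbon and by stabilising the carbanion at C4a (the C6 sulfonate pulls in the same direction). It also needs 6-endo over 5-exo closure, favoured by the poorly solvated cesium phenoxide in an aprotic medium and backed up by the Et2NH stage, which turns any unclosed 15 into a β-enaminone that can only close to the six-membered ring.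

Step 7
Reactants: 16 neopentyl 5,7-bis(benzyloxy)-2-(4-methoxyphenyl)-4-oxo-4H-chromene-6-sulfonate
Product: 17 neopentyl 5,7-dihydroxy-2-(4-methoxyphenyl)-4-oxo-4H-chromene-6-sulfonate
Conditions: H2 (1 atm), Pd/C (10%), EtOAc–MeOH, rt
Reagents that add atoms: none
Why: Catalytic hydrogenolysis of the two benzyl aryl ethers over palladium on carbon; the neopentyl sulfonate, the aryl methyl ether and the chromone C2–C3 double bond are not expected to react at 1 atm and room temperature.

Step 8
Reactants: 17 neopentyl 5,7-dihydroxy-2-(4-methoxyphenyl)-4-oxo-4H-chromene-6-sulfonate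
Product: 19 niruriflavone (5,7-dihydroxy-2-(4-methoxyphenyl)-4-oxo-4H-chromene-6-sulfonic acid), via tetramethylammonium sulfonate 18 (not isolated)
Conditions: Me4NCl, DMF, 160 °C; then 1 M HCl, reversed-phase (C18) purification
Reagents that add atoms: none
Why: SN2 dealkylation of the neopentyl sulfonate by chloride at high temperature in a dipolar aprotic solvent, the usual way to unmask neopentyl-protected arenesulfonic acids; acidification of the salt then gives the free sulfonic acid.

## Compound list

1 | 4-bromo-2,6-difluorobenzenesulfonyl chloride | O=S(=O)(Cl)c1c(F)cc(Br)cc1F | starting material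
2 | neopentyl alcohol (2,2-dimethylpropan-1-ol) | CC(C)(C)CO | starting material
3 | neopentyl 4-bromo-2,6-difluorobenzenesulfonate | CC(C)(C)COS(=O)(=O)c1c(F)cc(Br)cc1F | intermediate
4 | benzyl alcohol | OCc1ccccc1 | starting material
5 | neopentyl 2,6-bis(benzyloxy)-4-bromobenzenesulfonate | CC(C)(C)COS(=O)(=O)c1c(OCc2ccccc2)cc(Br)cc1OCc1ccccc1 | intermediate
6 | neopentyl 2,6-bis(benzyloxy)-4-(4,4,5,5-tetramethyl-1,3,2-dioxaborolan-2-yl)benzenesulfonate | CC(C)(C)COS(=O)(=O)c1c(OCc2ccccc2)cc(B2OC(C)(C)C(C)(C)O2)cc1OCc1ccccc1 | intermediate (not isolated)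
7 | neopentyl 2,6-bis(benzyloxy)-4-hydroxybenzenesulfonate | CC(C)(C)COS(=O)(=O)c1c(OCc2ccccc2)cc(O)cc1OCc1ccccc1 | intermediate
8 | neopentyl 2,6-bis(benzyloxy)-3-bromo-4-hydroxybenzenesulfonate | CC(C)(C)COS(=O)(=O)c1c(OCc2ccccc2)c(Br)c(O)cc1OCc1ccccc1 | intermediate
9 | neopentyl 2,6-bis(benzyloxy)-3-bromo-4-(trimethylsilyloxy)benzenesulfonate | CC(C)(C)COS(=O)(=O)c1c(OCc2ccccc2)c(Br)c(O[Si](C)(C)C)cc1OCc1ccccc1 | intermediate (not isolated)
10 | neopentyl 2,6-bis(benzyloxy)-3-lithio-4-(trimethylsilyloxy)benzenesulfonate | CC(C)(C)COS(=O)(=O)c1c(OCc2ccccc2)c([Li])c(O[Si](C)(C)C)cc1OCc1ccccc1 | intermediate (not isolated)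
11 | lithium 3,5-bis(benzyloxy)-4-(neopentyloxysulfonyl)-2-(trimethylsilyl)phenoxide | CC(C)(C)COS(=O)(=O)c1c(OCc2ccccc2)c([Si](C)(C)C)c([O-])cc1OCc1ccccc1.[Li+] | intermediate (not isolated)
12 | neopentyl 2,6-bis(benzyloxy)-4-(trifluoromethylsulfonyloxy)-3-(trimethylsilyl)benzenesulfonate | CC(C)(C)COS(=O)(=O)c1c(OCc2ccccc2)c([Si](C)(C)C)c(OS(=O)(=O)C(F)(F)F)cc1OCc1ccccc1 | intermediate
13 | 3-(4-methoxyphenyl)propiolic acid | COc1ccc(C#CC(=O)O)cc1 | starting material
14 | neopentyl 2,6-bis(benzyloxy)-3,4-didehydrobenzenesulfonate (aryne) | CC(C)(C)COS(=O)(=O)C1=C(OCc2ccccc2)C#CC=C1OCc1ccccc1 | intermediate (not isolated)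
15 | neopentyl 2,6-bis(benzyloxy)-4-hydroxy-3-[3-(4-methoxyphenyl)prop-2-ynoyl]benzenesulfonate (present as its cesium phenoxide) | COc1ccc(C#CC(=O)c2c(O)cc(OCc3ccccc3)c(S(=O)(=O)OCC(C)(C)C)c2OCc2ccccc2)cc1 | intermediate (not isolated)
16 | neopentyl 5,7-bis(benzyloxy)-2-(4-methoxyphenyl)-4-oxo-4H-chromene-6-sulfonate | COc1ccc(-c2cc(=O)c3c(OCc4ccccc4)c(S(=O)(=O)OCC(C)(C)C)c(OCc4ccccc4)cc3o2)cc1 | intermediate
17 | neopentyl 5,7-dihydroxy-2-(4-methoxyphenyl)-4-oxo-4H-chromene-6-sulfonate | COc1ccc(-c2cc(=O)c3c(O)c(S(=O)(=O)OCC(C)(C)C)c(O)cc3o2)cc1 | intermediate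
18 | tetramethylammonium 5,7-dihydroxy-2-(4-methoxyphenyl)-4-oxo-4H-chromene-6-sulfonate | COc1ccc(-c2cc(=O)c3c(O)c(S(=O)(=O)[O-])c(O)cc3o2)cc1.C[N+](C)(C)C | intermediate (not isolated)
19 | niruriflavone (5,7-dihydroxy-2-(4-methoxyphenyl)-4-oxo-4H-chromene-6-sulfonic acid) | COc1ccc(-c2cc(=O)c3c(O)c(S(=O)(=O)O)c(O)cc3o2)cc1 | target

## Step count

Total steps: 8. Longest linear sequence: 8 steps (1 to 19).

## Steps most likely to fail

**Step 6 (proposed new method).** The cesium propiolate may lose CO2 at the reaction temperature. The C4a carbanion may pick up a proton before the acyl group moves, leaving an aryl ester. The carboxylate may add at the wrong aryne carbon, or the phenoxide may close 5-exo. The fallback uses known chemistry and sets out from phenol 7. Ortho-iodination (NIS, CH2Cl2, 0 °C) would give neopentyl 2,6-bis(benzyloxy)-4-hydroxy-3-iodobenzenesulfonate F1. Palladium-catalysed carbonylative Sonogashira annulation of F1 with commercial 1-ethynyl-4-methoxybenzene (CO 1 atm, PdCl2(PPh3)2, Et2NH, DMF, 60–80 °C) would form ynone 15 in the flask, and the amine closes it to the flavone. The route is rejoined at 16.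

**Step 8.** At 160 °C a methyl group may pass from the tetramethylammonium ion to a phenolic oxygen, chloride may attack the 4'-methyl ether, or the electron-rich ring may lose its sulfonate during heating or acidification. The fallback sets out from 16 and cleaves the ester before the phenols are unmasked, with a nucleophile that carries no transferable alkyl group. NaN3 in DMSO at 100 °C would give sodium 5,7-bis(benzyloxy)-2-(4-methoxyphenyl)-4-oxo-4H-chromene-6-sulfonate F2. Hydrogenolysis (H2, Pd/C, MeOH–H2O, rt) would give sodium 5,7-dihydroxy-2-(4-methoxyphenyl)-4-oxo-4H-chromene-6-sulfonate F3. Acidification with 1 M HCl and reversed-phase purification come back to the route at 19.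

**Step 5.** The aryllithium may be protonated or may attack a sulfonate group before the silyl group has moved to the doubly flanked carbon, and over-bromination in step 4 would also starve this step. The fallback sets out from phenol 7 and uses directed ortho-metalation with an external silyl electrophile, which needs neither the bromide nor the silyl migration.
- Isopropyl isocyanate with catalytic Et3N in CH2Cl2 would give neopentyl 2,6-bis(benzyloxy)-4-[(isopropylcarbamoyl)oxy]benzenesulfonate F4.
- N-silylation in the flask (TMSOTf, TMEDA, Et2O), ortho-lithiation (n-BuLi, TMEDA, −78 °C) and a TMSCl quench would give neopentyl 2,6-bis(benzyloxy)-4-[(isopropylcarbamoyl)oxy]-3-(trimethylsilyl)benzenesulfonate F5 after work-up.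
- DBU and Et2NH in MeCN at 40 °C would remove the carbamate to give neopentyl 2,6-bis(benzyloxy)-4-hydroxy-3-(trimethylsilyl)benzenesulfonate F6, which is triflated in the same flask with PhNTf2. The route is rejoined at 12.

## Further compounds

F1 | step 6 | neopentyl 2,6-bis(benzyloxy)-4-hydroxy-3-iodobenzenesulfonate | CC(C)(C)COS(=O)(=O)c1c(OCc2ccccc2)c(I)c(O)cc1OCc1ccccc1
F2 | step 8 | sodium 5,7-bis(benzyloxy)-2-(4-methoxyphenyl)-4-oxo-4H-chromene-6-sulfonate | COc1ccc(-c2cc(=O)c3c(OCc4ccccc4)c(S(=O)(=O)[O-])c(OCc4ccccc4)cc3o2)cc1.[Na+]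
F3 | step 8 | sodium 5,7-dihydroxy-2-(4-methoxyphenyl)-4-oxo-4H-chromene-6-sulfonate | COc1ccc(-c2cc(=O)c3c(O)c(S(=O)(=O)[O-])c(O)cc3o2)cc1.[Na+]
F4 | step 5 | neopentyl 2,6-bis(benzyloxy)-4-[(isopropylcarbamoyl)oxy]benzenesulfonate | CC(C)NC(=O)Oc1cc(OCc2ccccc2)c(S(=O)(=O)OCC(C)(C)C)c(OCc2ccccc2)c1
F5 | step 5 | neopentyl 2,6-bis(benzyloxy)-4-[(isopropylcarbamoyl)oxy]-3-(trimethylsilyl)benzenesulfonate | CC(C)NC(=O)Oc1cc(OCc2ccccc2)c(S(=O)(=O)OCC(C)(C)C)c(OCc2ccccc2)c1[Si](C)(C)C
F6 | step 5 | neopentyl 2,6-bis(benzyloxy)-4-hydroxy-3-(trimethylsilyl)benzenesulfonate | CC(C)(C)COS(=O)(=O)c1c(OCc2ccccc2)c([Si](C)(C)C)c(O)cc1OCc1ccccc1
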